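**Retrosynthetic overview**
- The strategy rests on the ring C ether oxygen that joins the fully substituted C9 to the spiro carbon C13, and on ring D (C13–C14=C15–O–C16), an acid-labile enol ether on that same carbon. Ring D is carried as its saturated C15 methyl acetal and unmasked at the end (C8 acetate, loss of MeOH, desilylation).
- Rings C and D together: the O9–C13 and O16–C15 bonds are cut back to an 8α,9α-diol whose side chain carries a C13–C16 epoxide and a C15 dimethyl acetal; one acid-triggered cascade closes both.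
- The diol comes from OsO4 on a C8=C9 alkene flanked by a 7β-silyloxy-6-ketone. C9–C11 comes from adding an epoxy-acetylide (C13 from Sharpless epoxidation) to a C9 ketone, then dehydration and diimide reduction.
- Ring A is closed onto ring B by intramolecular tert-alkylation at C5 (C4–C5 bond, cis fusion). C10 is set by Pd-catalysed decarboxylative allylation of a quinone-monoketal-derived enolate.
- Ring order: B (from a phenol), then A, then C and D in one step.

Key step: step 20

Remark: locants are labdane locants (C1–C20). The SMILES encodes the A/B-cis compound (5R,7R,8R,9S,10S,13S; H-5 and the C10 methyl on the same face) and that compound is made. 4-Methoxy-2,6-dimethylphenol and 2-[(trimethylsilyl)methyl]allyl acetate are taken as commercial. The C15 acetal epimers are carried as a mixture.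

**Side-chain fragment**

Step 1
Reactants: 1 2-[(trimethylsilyl)methyl]prop-2-en-1-yl acetate
Product: 2 4,4-dimethoxy-2-methylidenebutyl acetate
Conditions: HC(OMe)3 (5 equiv), Me3SiOTf (5 mol%), CH2Cl2, −78 → −40 °C
Reagents that add atoms: trimethyl orthoformate COC(OC)OC
Why: Hosomi–Sakurai allylation; Me3SiOTf ionises the orthoformate to a dimethoxycarbenium ion that the allylsilane captures at its γ-carbon with loss of silicon, which should give the 2-substituted allyl acetate carrying the dimethyl acetal (C14–C15).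

Step 2
Reactants: 2 4,4-dimethoxy-2-methylidenebutyl acetate
Product: 3 2-(2,2-dimethoxyethyl)prop-2-en-1-ol
Conditions: K2CO3 (cat.), MeOH, rt
Reagents that add atoms: none
Why: Base-catalysed transesterification of a primary acetate, which leaves the acetal and the 1,1-disubstituted alkene untouched.

Step 3
Reactants: 3 2-(2,2-dimethoxyethyl)prop-2-en-1-ol
Product: 4 [(2S)-2-(2,2-dimethoxyethyl)oxiran-2-yl]methanol
Conditions: Ti(OiPr)4 (10 mol%), L-(+)-DIPT (12 mol%), t-BuOOH, 4 Å MS, CH2Cl2, −20 °C
Reagents that add atoms: tert-butyl hydroperoxide CC(C)(C)OO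
Why: Sharpless asymmetric epoxidation of a 2-substituted allylic alcohol; L-(+)-tartrate should deliver oxygen to the face that gives the (S)-epoxy alcohol (the sense in which allyl alcohol gives (S)-glycidol), which sets C13 by reagent control.

Step 4
Reactants: 4 [(2S)-2-(2,2-dimethoxyethyl)oxiran-2-yl]methanol
Product: 5 (2R)-2-(2,2-dimethoxyethyl)oxirane-2-carbaldehyde
Conditions: Dess–Martin periodinane, NaHCO3, CH2Cl2, 0 °C
Reagents that add atoms: none
Why: Buffered Dess–Martin oxidation of a primary alcohol; the aldehyde has no α-hydrogen, so C13 cannot epimerise.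

Step 5
Reactants: 5 (2R)-2-(2,2-dimethoxyethyl)oxirane-2-carbaldehyde
Product: 6 (2S)-2-(2,2-dimethoxyethyl)-2-ethynyloxirane
Conditions: dimethyl (1-diazo-2-oxopropyl)phosphonate, K2CO3, MeOH, 0 °C → rt
Reagents that add atoms: dimethyl (1-diazo-2-oxopropyl)phosphonate CC(=O)C(=[N+]=[N-])P(=O)(OC)OC
Why: Seyferth–Gilbert homologation with the Ohira–Bestmann reagent turns the non-enolisable aldehyde into the terminal alkyne (the new carbon is C11) under carbonate/methanol conditions that a 2,2-disubstituted epoxide should tolerate.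

**Rings B and A**

Step 6
Reactants: 7 4-methoxy-2,6-dimethylphenol
Product: 8 4,4-dimethoxy-2,6-dimethylcyclohexa-2,5-dien-1-one
Conditions: PhI(OAc)2, MeOH, 0 °C → rt
Reagents that add atoms: methanol CO
Why: Oxidative dearomatisation of a p-methoxyphenol by trivalent iodine in methanol, the standard entry to quinone monoketals; the ketal sits at C6 and the free carbonyl (C9) is flanked by both methyl-bearing carbons.

Step 7
Reactants: 8 4,4-dimethoxy-2,6-dimethylcyclohexa-2,5-dien-1-one
Product: 10 allyl (4,4-dimethoxy-2,6-dimethylcyclohexa-1,5-dien-1-yl) carbonate, via lithium dienolate 9 (not isolated)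
Conditions: LiBH(s-Bu)3 (L-Selectride, 1.05 equiv), THF, −78 °C; then allyl chloroformate, −78 → 0 °C
Reagents that add atoms: allyl chloroformate C=CCOC(=O)Cl
Why: Reductive enolate trapping; the hindered hydride adds 1,4 to the unsubstituted β-carbon (1,2-addition is blocked by the two α-methyl groups) and the regiodefined enolate is O-acylated by the chloroformate.

Step 8
Reactants: 10 allyl (4,4-dimethoxy-2,6-dimethylcyclohexa-1,5-dien-1-yl) carbonate
Product: 11 (6S)-6-allyl-4,4-dimethoxy-2,6-dimethylcyclohex-2-en-1-one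
Conditions: Pd2(dba)3 (2.5 mol%), (R)-t-BuPHOX (6 mol%), THF, 25 °C
Reagents that add atoms: none
Why: Decarboxylative asymmetric allylic alkylation (Tsuji type) of an allyl enol carbonate; zerovalent palladium ionises the carbonate, CO2 is lost and the tetrasubstituted enolate is C-allylated under ligand control, which should set the quaternary C10 as (S) (ligand enantiomer chosen by analogy with 2-allyl-2-methylcyclohexanone).

Step 9
Reactants: 11 (6S)-6-allyl-4,4-dimethoxy-2,6-dimethylcyclohex-2-en-1-one
Product: 13 (6S)-4,4-dimethoxy-2,6-dimethyl-6-(4-methylpent-4-en-1-yl)cyclohex-2-en-1-one, via B-alkyl-9-BBN adduct 12 (not isolated)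
Conditions: 9-BBN, THF, 0 °C → rt; then 2-bromopropene, Pd(dppf)Cl2 (5 mol%), AsPh3, Cs2CO3, DMF/H2O, rt
Reagents that add atoms: 2-bromopropene CC(Br)=C
Why: Anti-Markovnikov hydroboration of the terminal alkene followed by B-alkyl Suzuki–Miyaura coupling extends the allyl group to the C1–C4 chain with both C4 methyl carbons, without touching the hindered enone.

Step 10
Reactants: 13 (6S)-4,4-dimethoxy-2,6-dimethyl-6-(4-methylpent-4-en-1-yl)cyclohex-2-en-1-one
Product: 14 (6S)-6-(4-chloro-4-methylpentyl)-2,6-dimethylcyclohex-2-ene-1,4-dione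
Conditions: HCl (4 M in 1,4-dioxane), CH2Cl2, 0 °C; then H2O, rt
Reagents that add atoms: hydrogen chloride Cl; water O
Why: Markovnikov hydrochlorination of the 1,1-disubstituted alkene gives the tertiary chloride at C4, and the same acid with water hydrolyses the allylic ketal to the C6 ketone; C10 is quaternary, so the ene-dione cannot aromatise.

Step 11
Reactants: 14 (6S)-6-(4-chloro-4-methylpentyl)-2,6-dimethylcyclohex-2-ene-1,4-dione
Product: 16 (4aR,8aS)-2,5,5,8a-tetramethyl-4a,5,6,7,8,8a-hexahydronaphthalene-1,4-dione, via trimethylsilyl dienol ether 15 (not isolated)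
Conditions: LiN(SiMe3)2, Me3SiCl, THF, −78 °C; solvent exchange; TiCl4, CH2Cl2, −78 °C
Reagents that add atoms: none
Why: Lewis-acid-mediated intramolecular α-tert-alkylation of a silyl enol ether; enolisation can occur only at C5 (C10 has no hydrogen, C7 is sp2), TiCl4 ionises the tertiary chloride and the C4 cation is captured by C5 in a six-membered closure, and because the tether on C10 reaches C5 only from its own face, H-5 ends up cis to the C10 methyl.

**Union with the side chain**

Step 12
Reactants: 16 (4aR,8aS)-2,5,5,8a-tetramethyl-4a,5,6,7,8,8a-hexahydronaphthalene-1,4-dione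
Product: 18 (4aR,8aS)-4-hydroxy-2,5,5,8a-tetramethyloctahydronaphthalen-1(2H)-one (epimers at C2 and C4), via dilithium enolate alkoxide 17 (not isolated)
Conditions: LiBH(s-Bu)3 (2.5 equiv), THF, −78 → 0 °C; aq. NH4Cl
Reagents that add atoms: none
Why: Conjugate plus 1,2-reduction; hydride adds 1,4 at C7 (the unsubstituted β-carbon of the C9 enone) so that C9 is masked as its enolate while a second equivalent reduces the more accessible C6 ketone, and the C6 and C8 configurations do not matter because both centres become sp2 later.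

Step 13
Reactants: 18 (4aR,8aS)-4-hydroxy-2,5,5,8a-tetramethyloctahydronaphthalen-1(2H)-one; 6 (2S)-2-(2,2-dimethoxyethyl)-2-ethynyloxirane
Product: 20 (5R,10S,13S)-13,16-epoxy-15,15-dimethoxylabd-11-yne-6,9-diol (epimers at C6, C8, C9), via lithium acetylide 19 (not isolated)
Conditions: 6 (3 equiv), n-BuLi, THF, −78 °C; then 18, −78 → 0 °C
Reagents that add atoms: none
Why: 1,2-Addition of a lithium acetylide to a hindered α,α,α'-trisubstituted cyclohexanone (the 2,2,6-trimethylcyclohexanone case) forms C9–C11; the acetylide cannot eliminate into the neighbouring epoxide, C5 is not epimerisable while C6 is an alkoxide, and the C9 configuration is erased in step 15.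

Step 14
Reactants: 20 (5R,10S,13S)-13,16-epoxy-15,15-dimethoxylabd-11-yne-6,9-diol
Product: 21 (5R,10S,13S)-13,16-epoxy-9-hydroxy-15,15-dimethoxylabd-11-yn-6-one (epimers at C8, C9)
Conditions: Dess–Martin periodinane, NaHCO3, CH2Cl2, 0 °C → rt
Reagents that add atoms: none
Why: Dess–Martin oxidation of the secondary C6 alcohol beside an unreactive tertiary propargylic alcohol, buffered to protect epoxide and acetal.

Step 15
Reactants: 21 (5R,10S,13S)-13,16-epoxy-9-hydroxy-15,15-dimethoxylabd-11-yn-6-one
Product: 22 (5R,10S,13S)-13,16-epoxy-15,15-dimethoxylabd-8-en-11-yn-6-one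
Conditions: Martin sulfurane, CH2Cl2, 0 °C → rt
Reagents that add atoms: none
Why: Neutral dehydration of a tertiary propargylic alcohol; C10 is quaternary, so only H-8 can be lost and the conjugated C8=C9 enyne should be the single regioisomer.

Step 16
Reactants: 22 (5R,10S,13S)-13,16-epoxy-15,15-dimethoxylabd-8-en-11-yn-6-one
Product: 23 (5R,10S,13R)-13,16-epoxy-15,15-dimethoxylabd-8-en-6-one
Conditions: 2-nitrobenzenesulfonyl hydrazide (excess, in portions), Et3N, CH2Cl2, rt
Reagents that add atoms: none
Why: Diimide reduction; concerted syn 1,2-transfer of hydrogen saturates the alkyne and then the cis-alkene but should leave the tetrasubstituted C8=C9 alkene, the ketone and the epoxide alone, and no metal is present that could open the vinyl-epoxide stage.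

Step 17
Reactants: 23 (5R,10S,13R)-13,16-epoxy-15,15-dimethoxylabd-8-en-6-one
Product: 25 (5R,7R,10S,13R)-13,16-epoxy-7-hydroxy-15,15-dimethoxylabd-8-en-6-one, via potassium dienolate 24 (not isolated)
Conditions: KN(SiMe3)2, THF, −78 °C; 2-(phenylsulfonyl)-3-phenyloxaziridine, −78 °C; aq. NH4Cl
Reagents that add atoms: 2-(phenylsulfonyl)-3-phenyloxaziridine O=S(=O)(N1OC1c1ccccc1)c1ccccc1
Why: Enolate hydroxylation with an N-sulfonyloxaziridine; the base removes the doubly activated H-7 (α to the ketone and allylic, whereas H-5 is far more hindered), the dienolate reacts at its α-carbon, and the oxidant should come from the β face because C1 and C4 of ring A cover the α face, giving 7β-OH.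

Step 18
Reactants: 25 (5R,7R,10S,13R)-13,16-epoxy-7-hydroxy-15,15-dimethoxylabd-8-en-6-one
Product: 26 (5R,7R,10S,13R)-7-(tert-butyldimethylsilyloxy)-13,16-epoxy-15,15-dimethoxylabd-8-en-6-one
Conditions: t-BuMe2SiCl, imidazole, DMAP (cat.), DMF, 40 °C
Reagents that add atoms: tert-butyldimethylsilyl chloride CC(C)(C)[Si](C)(C)Cl
Why: Silylation of the secondary α-hydroxy ketone under weakly basic conditions that leave epoxide and acetal intact.

Step 19
Reactants: 26 (5R,7R,10S,13R)-7-(tert-butyldimethylsilyloxy)-13,16-epoxy-15,15-dimethoxylabd-8-en-6-one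
Product: 28 (5R,7R,8R,9S,10S,13R)-7-(tert-butyldimethylsilyloxy)-13,16-epoxy-8,9-dihydroxy-15,15-dimethoxylabdan-6-one, via cyclic osmate ester 27 (not isolated)
Conditions: OsO4 (1.1 equiv), pyridine, THF, 0 °C → rt; then aq. NaHSO3
Reagents that add atoms: osmium tetroxide O=[Os](=O)(=O)=O
Why: Stoichiometric OsO4–pyridine cis-dihydroxylation of the tetrasubstituted alkene through a [3+2] osmate ester; addition should occur on the α face, anti to the allylic 7β-silyloxy group (the empirical anti rule for allylic ethers) and to the C10 methyl, giving the 8α,9α-diol.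

**Rings C and D, end game**

Step 20
Reactants: 28 (5R,7R,8R,9S,10S,13R)-7-(tert-butyldimethylsilyloxy)-13,16-epoxy-8,9-dihydroxy-15,15-dimethoxylabdan-6-one
Product: 30 (5R,7R,8R,9S,10S,13S)-7-(tert-butyldimethylsilyloxy)-9,13:15,16-diepoxy-8-hydroxy-15-methoxylabdan-6-one (C15 epimers), via 9,13-epoxy-16-hydroxy acetal 29 (not isolated)
Conditions: camphorsulfonic acid (0.1 equiv), 4 Å MS, CH2Cl2, 0 °C → rt
Reagents that add atoms: none
Why: The acid activates the 2,2-disubstituted epoxide and the 9α-hydroxyl attacks the tertiary carbon C13 from the rear (5-exo-tet, ring C), which frees the C16 hydroxyl; the same acid ionises the dimethyl acetal and the C16 hydroxyl captures the C15 oxocarbenium ion (5-exo-trig, ring D) with loss of methanol. The closest known reactions are the acid-catalysed 5-exo opening of 2,2-disubstituted and trisubstituted epoxides by tertiary alcohols (tetrahydrofuran formation in polyether synthesis) and intramolecular transacetalisation to 2-methoxytetrahydrofurans. C13 is the only new stereocentre that matters; it is set by inversion of the (13R)-epoxide from the Sharpless step, giving 13S, while C15 forms as both epimers and is erased in step 22. The step needs attack by O9 and not O8, and at C13 and not C16: O9 closes a five-membered ring where O8 would close a six-membered one, and under acid the developing positive charge sits on the tertiary C13, which also disfavours the 6-endo path to C16. Because ring D is formed as the saturated acetal, no enol ether is present that could aromatise to a furan in the acid.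

Step 21
Reactants: 30 (5R,7R,8R,9S,10S,13S)-7-(tert-butyldimethylsilyloxy)-9,13:15,16-diepoxy-8-hydroxy-15-methoxylabdan-6-one
Product: 32 (5R,7R,8R,9S,10S,13S)-8-acetoxy-7-(tert-butyldimethylsilyloxy)-9,13:15,16-diepoxy-15-methoxylabdan-6-one (C15 epimers), via lithium C8 alkoxide 31 (not isolated)
Conditions: LiN(SiMe3)2 (1.1 equiv), THF, −78 °C; then AcCl, −78 → −20 °C
Reagents that add atoms: acetyl chloride CC(=O)Cl
Why: O-Acylation of a preformed lithium tert-alkoxide, the usual answer to hindered tertiary alcohols that resist amine-catalysed acylation; O–H deprotonation at −78 °C should be faster than enolisation of the hindered ketone, and the acetal is never exposed to acid.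

Step 22
Reactants: 32 (5R,7R,8R,9S,10S,13S)-8-acetoxy-7-(tert-butyldimethylsilyloxy)-9,13:15,16-diepoxy-15-methoxylabdan-6-one
Product: 33 (5R,7R,8R,9S,10S,13S)-8-acetoxy-7-(tert-butyldimethylsilyloxy)-9,13:15,16-diepoxylabd-14-en-6-one
Conditions: Me3SiOTf (1.3 equiv), i-Pr2NEt (2 equiv), CH2Cl2, −40 → 0 °C
Reagents that add atoms: none
Why: Base-buffered elimination of methanol from an acetal; the silyl triflate ionises the cyclic methyl acetal to the C15 oxocarbenium ion and the hindered amine removes H-14, so that the acid-labile dihydrofuran never meets free acid.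

Step 23
Reactants: 33 (5R,7R,8R,9S,10S,13S)-8-acetoxy-7-(tert-butyldimethylsilyloxy)-9,13:15,16-diepoxylabd-14-en-6-one
Product: 34 (5R,7R,8R,9S,10S,13S)-8-acetoxy-9,13:15,16-diepoxy-7-hydroxylabd-14-en-6-one (CNP0275274.1)
Conditions: Bu4NF (1.2 equiv), AcOH (1.0 equiv), THF, 0 °C
Reagents that add atoms: none
Why: Fluoride cleavage of the silyl ether, buffered with acetic acid to stay near neutral, so that neither base-induced acyl migration or α-ketol epimerisation nor acid-induced aromatisation of ring D should occur.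

**Compound list**
1 | 2-[(trimethylsilyl)methyl]prop-2-en-1-yl acetate | CC(=O)OCC(=C)C[Si](C)(C)C | starting material
2 | 4,4-dimethoxy-2-methylidenebutyl acetate | CC(=O)OCC(=C)CC(OC)OC | intermediate
3 | 2-(2,2-dimethoxyethyl)prop-2-en-1-ol | OCC(=C)CC(OC)OC | intermediate
4 | [(2S)-2-(2,2-dimethoxyethyl)oxiran-2-yl]methanol | OC[C@@]1(CC(OC)OC)CO1 | intermediate
5 | (2R)-2-(2,2-dimethoxyethyl)oxirane-2-carbaldehyde | O=C[C@@]1(CC(OC)OC)CO1 | intermediate
6 | (2S)-2-(2,2-dimethoxyethyl)-2-ethynyloxirane | C#C[C@@]1(CC(OC)OC)CO1 | intermediate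
7 | 4-methoxy-2,6-dimethylphenol | COc1cc(C)c(O)c(C)c1 | starting material
8 | 4,4-dimethoxy-2,6-dimethylcyclohexa-2,5-dien-1-one | COC1(OC)C=C(C)C(=O)C(C)=C1 | intermediate
9 | lithium 4,4-dimethoxy-2,6-dimethylcyclohexa-1,5-dien-1-olate | [Li]OC1=C(C)CC(OC)(OC)C=C1C | intermediate
10 | allyl (4,4-dimethoxy-2,6-dimethylcyclohexa-1,5-dien-1-yl) carbonate | C=CCOC(=O)OC1=C(C)CC(OC)(OC)C=C1C | intermediate
11 | (6S)-6-allyl-4,4-dimethoxy-2,6-dimethylcyclohex-2-en-1-one | O=C1C(C)=CC(OC)(OC)C[C@]1(C)CC=C | intermediate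
12 | 9-BBN adduct of 11 (boron on the terminal carbon of the former allyl group) | O=C1C(C)=CC(OC)(OC)C[C@]1(C)CCCB1C2CCCC1CCC2 | intermediate
13 | (6S)-4,4-dimethoxy-2,6-dimethyl-6-(4-methylpent-4-en-1-yl)cyclohex-2-en-1-one | O=C1C(C)=CC(OC)(OC)C[C@]1(C)CCCC(C)=C | intermediate
14 | (6S)-6-(4-chloro-4-methylpentyl)-2,6-dimethylcyclohex-2-ene-1,4-dione | O=C1C(C)=CC(=O)C[C@]1(C)CCCC(C)(C)Cl | intermediate
15 | (6S)-6-(4-chloro-4-methylpentyl)-2,6-dimethyl-4-(trimethylsilyloxy)cyclohexa-2,4-dien-1-one | C[Si](C)(C)OC1=C[C@](C)(CCCC(C)(C)Cl)C(=O)C(C)=C1 | intermediate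
16 | (4aR,8aS)-2,5,5,8a-tetramethyl-4a,5,6,7,8,8a-hexahydronaphthalene-1,4-dione (cis-fused; labdane C6 and C9 ketones, C7=C8) | CC1=CC(=O)[C@@H]2C(C)(C)CCC[C@]2(C)C1=O | intermediate
17 | dilithium salt: C9 enolate (C8=C9) and C6 alkoxide of the reduced bicycle | CC=1CC(O[Li])[C@@H]2C(C)(C)CCC[C@]2(C)C=1O[Li] | intermediate
18 | (4aR,8aS)-4-hydroxy-2,5,5,8a-tetramethyloctahydronaphthalen-1(2H)-one (labdane 6-ol, 9-one; epimers at C6 and C8) | CC1CC(O)[C@@H]2C(C)(C)CCC[C@]2(C)C1=O | intermediate
19 | lithium acetylide of 6 | [Li]C#C[C@@]1(CC(OC)OC)CO1 | intermediate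
20 | (5R,10S,13S)-13,16-epoxy-15,15-dimethoxylabd-11-yne-6,9-diol (epimers at C6, C8, C9) | CC1CC(O)[C@@H]2C(C)(C)CCC[C@]2(C)C1(O)C#C[C@@]1(CC(OC)OC)CO1 | intermediate
21 | (5R,10S,13S)-13,16-epoxy-9-hydroxy-15,15-dimethoxylabd-11-yn-6-one (epimers at C8, C9) | CC1CC(=O)[C@@H]2C(C)(C)CCC[C@]2(C)C1(O)C#C[C@@]1(CC(OC)OC)CO1 | intermediate
22 | (5R,10S,13S)-13,16-epoxy-15,15-dimethoxylabd-8-en-11-yn-6-one | CC=1CC(=O)[C@@H]2C(C)(C)CCC[C@]2(C)C=1C#C[C@@]3(CC(OC)OC)CO3 | intermediate
23 | (5R,10S,13R)-13,16-epoxy-15,15-dimethoxylabd-8-en-6-one | CC=1CC(=O)[C@@H]2C(C)(C)CCC[C@]2(C)C=1CC[C@@]3(CC(OC)OC)CO3 | intermediate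
24 | potassium 6,8-dienolate of 23 (O–C6=C7–C8=C9) | CC=1C=C(O[K])[C@@H]2C(C)(C)CCC[C@]2(C)C=1CC[C@@]3(CC(OC)OC)CO3 | intermediate
25 | (5R,7R,10S,13R)-13,16-epoxy-7-hydroxy-15,15-dimethoxylabd-8-en-6-one | CC=1[C@@H](O)C(=O)[C@@H]2C(C)(C)CCC[C@]2(C)C=1CC[C@@]3(CC(OC)OC)CO3 | intermediate
26 | (5R,7R,10S,13R)-7-(tert-butyldimethylsilyloxy)-13,16-epoxy-15,15-dimethoxylabd-8-en-6-one | CC=1[C@@H](O[Si](C)(C)C(C)(C)C)C(=O)[C@@H]2C(C)(C)CCC[C@]2(C)C=1CC[C@@]3(CC(OC)OC)CO3 | intermediate
27 | cyclic 8α,9α-osmate ester of 26 (hexavalent osmium; pyridine ligands not drawn) | O4[C@]1(C)[C@@H](O[Si](C)(C)C(C)(C)C)C(=O)[C@@H]2C(C)(C)CCC[C@]2(C)[C@@]1(O[Os]4(=O)=O)CC[C@@]3(CC(OC)OC)CO3 | intermediate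
28 | (5R,7R,8R,9S,10S,13R)-7-(tert-butyldimethylsilyloxy)-13,16-epoxy-8,9-dihydroxy-15,15-dimethoxylabdan-6-one (key-step precursor) | O[C@]1(C)[C@@H](O[Si](C)(C)C(C)(C)C)C(=O)[C@@H]2C(C)(C)CCC[C@]2(C)[C@@]1(O)CC[C@@]3(CC(OC)OC)CO3 | intermediate
29 | (5R,7R,8R,9S,10S,13S)-7-(tert-butyldimethylsilyloxy)-9,13-epoxy-8,16-dihydroxy-15,15-dimethoxylabdan-6-one | O[C@]1(C)[C@@H](O[Si](C)(C)C(C)(C)C)C(=O)[C@@H]2C(C)(C)CCC[C@]2(C)[C@@]13CC[C@@](CO)(CC(OC)OC)O3 | intermediate
30 | (5R,7R,8R,9S,10S,13S)-7-(tert-butyldimethylsilyloxy)-9,13:15,16-diepoxy-8-hydroxy-15-methoxylabdan-6-one (C15 epimers; key-step product) | O[C@]1(C)[C@@H](O[Si](C)(C)C(C)(C)C)C(=O)[C@@H]2C(C)(C)CCC[C@]2(C)[C@@]12CC[C@@]1(CC(OC)OC1)O2 | intermediate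
31 | lithium C8 alkoxide of 30 | [Li]O[C@]1(C)[C@@H](O[Si](C)(C)C(C)(C)C)C(=O)[C@@H]2C(C)(C)CCC[C@]2(C)[C@@]12CC[C@@]1(CC(OC)OC1)O2 | intermediate
32 | (5R,7R,8R,9S,10S,13S)-8-acetoxy-7-(tert-butyldimethylsilyloxy)-9,13:15,16-diepoxy-15-methoxylabdan-6-one (C15 epimers) | CC(=O)O[C@]1(C)[C@@H](O[Si](C)(C)C(C)(C)C)C(=O)[C@@H]2C(C)(C)CCC[C@]2(C)[C@@]12CC[C@@]1(CC(OC)OC1)O2 | intermediate
33 | (5R,7R,8R,9S,10S,13S)-8-acetoxy-7-(tert-butyldimethylsilyloxy)-9,13:15,16-diepoxylabd-14-en-6-one | CC(=O)O[C@]1(C)[C@@H](O[Si](C)(C)C(C)(C)C)C(=O)[C@@H]2C(C)(C)CCC[C@]2(C)[C@@]12CC[C@@]1(C=COC1)O2 | intermediate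
34 | (5R,7R,8R,9S,10S,13S)-8-acetoxy-9,13:15,16-diepoxy-7-hydroxylabd-14-en-6-one | CC(=O)O[C@]1(C)[C@@H](O)C(=O)[C@@H]2C(C)(C)CCC[C@]2(C)[C@@]12CC[C@@]1(C=COC1)O2 | target

**Step count**
Total: 23 steps. Longest linear sequence: 18 steps (steps 6–23, from 7).

**Three steps most likely to fail**

Step 11 (ring A closure). After ionisation the tertiary cation may lose a proton instead of being trapped, and the HCl so formed would strip the silyl group, so ring A would not close. The fallback sets out from 13 and comes back at 16. The ketal of 13 alone is hydrolysed (aqueous oxalic acid, THF) to the alkenyl ene-dione F1, which is converted as in step 11 (LiN(SiMe3)2, Me3SiCl) into the silyl dienol ether F2. Ring A is then closed by alkene activation instead of halide ionisation: Hg(OTf)2·PhNMe2 (MeNO2, −20 °C; then aq. NaCl) forms the mercurinium ion of the 1,1-disubstituted alkene and C5 attacks its more substituted carbon with the same cis geometry, giving the chloromercurial F3. Reduction with Bu3SnH (THF, 0 °C) turns the CH2HgCl group into the second C4 methyl of 16.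

Step 19 (dihydroxylation). The hindered tetrasubstituted alkene may react with poor facial selectivity (ring A lies on the α face, the silyl ether and C10 methyl on the β face) or not at all. The fallback sets out from 26 and comes back at 28, and replaces substrate control by reagent control: a preformed complex of OsO4 with an enantiopure C2-symmetric N,N'-dialkyl-1,2-diphenylethane-1,2-diamine (the enantiomer matched to the α face) in CH2Cl2 at −78 °C, then NaHSO3. No new compound is made.

Step 20 (key cascade). The C8 hydroxyl may compete for C13 (six-membered 8,13-ether), or the free ditertiary diol may rearrange under acid. The fallback sets out from 28 and comes back at 32, masking O8 as the acetate before closure. MeC(OMe)3 with pyridinium tosylate (cat., CH2Cl2, 0 °C) gives the cyclic 8,9-orthoacetate F4. Controlled hydrolysis (1 equiv H2O, pyridinium tosylate) opens it to the 8-acetate 9-alcohol F5; any 9-acetate isomer equilibrates with it under acid through the same dioxolanylium ion. Camphorsulfonic acid then lets only O9 close ring C and O16 close ring D, which gives 32 directly and also bypasses step 21.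

Further compounds
F1 | step 11 | (6S)-2,6-dimethyl-6-(4-methylpent-4-en-1-yl)cyclohex-2-ene-1,4-dione | O=C1C(C)=CC(=O)C[C@]1(C)CCCC(C)=C
F2 | step 11 | (6S)-2,6-dimethyl-6-(4-methylpent-4-en-1-yl)-4-(trimethylsilyloxy)cyclohexa-2,4-dien-1-one | C[Si](C)(C)OC1=C[C@](C)(CCCC(C)=C)C(=O)C(C)=C1
F3 | step 11 | cis-fused 5-[(chloromercurio)methyl]-2,5,8a-trimethyl-4a,5,6,7,8,8a-hexahydronaphthalene-1,4-dione (ring fusion as in 16, epimers at the CH2HgCl-bearing carbon) | CC1=CC(=O)[C@@H]2C(C)(C[Hg]Cl)CCC[C@]2(C)C1=O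
F0 | step 19 | none | none
F4 | step 20 | cyclic 8,9-O-(1-methoxyethylidene) orthoacetate of 28 | O4[C@]1(C)[C@@H](O[Si](C)(C)C(C)(C)C)C(=O)[C@@H]2C(C)(C)CCC[C@]2(C)[C@@]1(OC4(C)OC)CC[C@@]3(CC(OC)OC)CO3
F5 | step 20 | 8-O-acetyl derivative of 28 (9-hydroxyl free) | CC(=O)O[C@]1(C)[C@@H](O[Si](C)(C)C(C)(C)C)C(=O)[C@@H]2C(C)(C)CCC[C@]2(C)[C@@]1(O)CC[C@@]3(CC(OC)OC)CO3
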